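Tuesday's run took 3.55 times the partner of Wednesday's run and gave 2.80 times the target at 120 s, so partner pays, but less than in proportion. We have material for one more flask, and five recipes to choose from.

| flask | substrate | partner | remark | time |
|---|---|---|---|---|
| Wednesday's | 0.020 M | 0.0093 M (fed, over 3.0 min) | run made earlier |  |
| Tuesday's | 0.020 M | 0.033 M (fed, over 3.0 min) | run made earlier |  |
| Monday's | 0.028 M | 0.030 M (fed, over 3.0 min) | run made earlier |  |
| noon | 0.0050 M | 0.0300 M (fed, over 12 min) |  | 3.0 min |
| summer | 0.020 M | 0.0300 M (fed, over 3.0 min) |  | 3.0 min |
| autumn | 0.080 M | 0.0300 M (fed, over 1.5 min) |  | 3.0 min |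
| winter | 0.0060 M | 0.0500 M (fed, over 1.0 min) |  | 3.0 min |
| midnight | 0.0060 M | 0.0150 M (fed, over 3.0 min) |  | 3.0 min |

| Wednesday's: time / s | Wednesday's: target / % | Tuesday's: time / s | Tuesday's: target / % | Monday's: time / s | Monday's: target / % |
|---|---|---|---|---|---|
| 15.0 | 1.0 | 30.0 | 6.0 | 10.0 | 0 |
| 40.0 | 3.7 | 60.0 | 18.2 | 25.0 | 2.8 |
| 80.0 | 8.2 | 90.0 | 29.3 | 50.0 | 10.9 |
| 120 | 14.3 | 120 | 40.0 | 120 | 34.1 |

(each reading ± 1 percentage point)

- the numbers in the tables scatter with a standard deviation of 1 percentage point
- percentages count the whole charge, also what has not yet gone in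

- the flasks put in order of amount of target, in percent of the substrate charged, best first, at 3.0 min (noon / summer / autumn / winter / midnight)
- the amount of target, in percent of the substrate charged of the flask you put first, at 3.0 min
- the amount of target, in percent of the substrate charged of the flask you put last, at 3.0 min

We reckon in powers of ten and try one group. Crowding is log10 of c(substrate)/c(partner)², with c(partner) counting what has gone in by 3.0 min, measured from Tuesday's run. Wednesday's run stands at 1.10. Its loss of target over that distance gives the crowding toll, 2.55: the factor lost in percent target per power of ten of crowding, at equal time.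

Monday's run is the check, since it played no part in the toll. Its crowding is 0.229, so the toll gives 32.3% from Tuesday's reading. We read 34.1%, with a scatter of 1 percentage point.

| Flask | Crowding |
|---|---|
| winter | −0.884 |
| summer | 0.0828 |
| midnight | 0.162 |
| noon | 0.685 |
| autumn | 0.685 |

Winter has the lowest crowding, but it lies below Tuesday's mark, where no run stands. We trust its rank, not a factor, and we charge winter's recipe. Summer's crowding is less than midnight's, and noon ties with autumn.

The forecast reads winter > summer > midnight > autumn > noon, with 89% at the top and 24% at the bottom, and says “Autumn and noon are close.”; unlike our tie, it ranks autumn above noon.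

The flasks give winter > midnight > summer > noon > autumn, with winter at 74.0% and autumn at 32.1%.

    substrate → intermediate (k = 0.0100 s⁻¹)
    partner + intermediate → target (k = 5.50 M⁻¹ s⁻¹)
    target ⇌ isomer of the product (K = 30.0, k = 8.50 × 10⁻⁴ s⁻¹)
    substrate → decomposition product (k = 2.10 × 10⁻⁵ s⁻¹)
    2 intermediate → homo product (k = 4.50 M⁻¹ s⁻¹)

Winter's conversion of substrate is 83.5% at 3.00 min. From summer's 52.0%, the toll gives autumn 29.6%, against 32.1%. Taken the other way, it gives winter 129%, against that conversion of 83.5%.

A neighbour, like winter but with 0.013 M of partner, has crowding 0.286, so from midnight's 56.4% the toll gives 50.3%. The computed flask gives 65.0%, more than the toll's figure, with its partner fed over 1.0 min against midnight's 3.0 min.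

The readings stem from a simulated flask with made-up constants.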